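The earlier runs and the new flask were generated by integration with constants of no real substance, and the scatter is random.

**Small charge.** A small charge of 22 mM starting material in the noon run gives target 34.8% at 25.0 min, about the same as the 34.9% of the spring run with 43 mM, so I treat the loss of target as first order.

| setting | spring | noon | summer | dawn | larch | cedar | alder | ash |
|---|---|---|---|---|---|---|---|---|
| starting material | 43 mM | 22 mM | 32 mM | 43 mM | 43 mM | 43 mM (fed, over 32.0 min) | 43 mM | 43 mM |
| free catalyst | 0.86 mM | 0.86 mM | 0.86 mM | 1.7 mM | 0.86 mM | 0.86 mM | 0.86 mM | 0.86 mM |
| remark | run made earlier | run made earlier | run made earlier | run made earlier | a closed flask charged with all of it at once and left for 40 min | all but starting material at the start; starting material goes in evenly over 32.0 min, the run ends at 40 min | a tube with plug flow, the mixed feed as stated, residence time 40 min | a single well-mixed tank run continuously and read at steady state, 40 min in it on average |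
| time |  |  |  |  | 40 min | 40 min | 40 min |  |

| run | time / min | target / % | over-reaction product / % |
|---|---|---|---|
| spring | 4.00 | 10.1 | 0 |
| spring | 8.00 | 17.8 | 3.0 |
| spring | 12.0 | 23.9 | 4.0 |
| spring | 15.0 | 27.6 | 4.9 |
| spring | 20.0 | 31.9 | 8.8 |
| spring | 25.0 | 34.9 | 11.0 |
| noon | 4.00 | 10.5 | 0.7 |
| noon | 8.00 | 19.1 | 3.3 |
| noon | 12.0 | 25.2 | 3.4 |
| noon | 15.0 | 27.8 | 8.4 |
| noon | 20.0 | 33.2 | 8.9 |
| noon | 25.0 | 34.8 | 11.8 |
| summer | 4.00 | 11.4 | 1.0 |
| summer | 8.00 | 20.7 | 1.6 |
| summer | 12.0 | 24.8 | 2.9 |
| summer | 15.0 | 29.5 | 4.0 |
| summer | 20.0 | 32.2 | 7.8 |
| summer | 25.0 | 32.4 | 11.5 |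
| dawn | 5.00 | 21.9 | 2.0 |
| dawn | 10.0 | 37.9 | 2.8 |
| dawn | 15.0 | 45.7 | 10.5 |
| dawn | 20.0 | 50.7 | 14.5 |
| dawn | 25.0 | 50.9 | 19.2 |

(standard deviation of a reading: 1 percentage point)

- the stated concentrations are those of everything mixed, before any reaction; amounts are the same in each set-up
- the feed brings no volume worth counting
- the earlier runs were made in a closed, stirred flask

- the set-up with the highest share of target in all that became target or over-reaction product, at the outlet or at the end ("none" if the first two lie within 2 percentage points) (larch / cedar / alder / ash / none)
- share of target in all that became target or over-reaction product, at the outlet or at the end, larch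
- share of target in all that became target or over-reaction product, at the outlet or at the end, cedar
- share of target in all that became target or over-reaction product, at the outlet or at the end, alder
- share of target in all that became target or over-reaction product, at the outlet or at the end, ash

**Loss constant.** Over-reaction product divided by the time-integral of target gives k, the fraction of the target present lost per minute: 0.0211 min⁻¹ read from the dawn run, and 0.0199 min⁻¹ from spring, with half the catalyst. I use dawn, whose last over-reaction product stands higher above the scatter.

**Fraction left.** Target of age a keeps the fraction exp(−ka). With this loss, the share asked (the selectivity) is therefore the mean fraction left over the target made.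

**Two extremes.** If larch made its target in one burst at the start, the share would be 42.9%; if evenly over 40 min, 67.5%. Spring turned over 27.9% by 12.0 min and 18 percentage points in the next 13.0 min: making slows but continues, so I place larch between, and alder with it, each slice of the tube being a larch. Cedar's making starts from nothing and climbs while the feed runs, so I expect its target to be younger and place its share above 67.5%, below the 76.9% of a straight rise from zero. Ash, with mean time τ, gives 1/(1+kτ) = 54.2%.

**The forecast.** It says 62.5% for larch, 74% for cedar, 62.5% for alder, 54% for ash, with cedar “best because material is younger”.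

**The flask.** The best is cedar: larch 60.8%, cedar 72.7%, alder 60.8%, ash 54.3%.

    catalyst intermediate → free catalyst + target (k = 0.660 s⁻¹)
    starting material + free catalyst → catalyst intermediate (k = 0.620 M⁻¹ s⁻¹)
    free catalyst ⇌ dormant form (K = 2.10, k = 3.80 × 10⁻⁴ s⁻¹)
    target → over-reaction product (k = 3.50 × 10⁻⁴ s⁻¹)

**Slowing supply.** In larch, the half-life of starting material by its step, 22 min with the charges held, reaches 43 min at 40.0 min, longer than target's 33 min by its loss. At that time larch makes target at 0.895 of the rate at which it uses it up, each step taken net. Larch read at 10 min has the extremes 81.0% and 90.2%, and gives 89.5%.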